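# Proposed total synthesis of stenosporic acid (15)

## Analysis of the target

Stenosporic acid 15 is a depside in which two benzene rings are joined through an aryl ester, and it has no stereocentre. Ring A is a 2-hydroxy-4-methoxy-6-propylbenzoyl unit, and ring B is a 2-hydroxy-6-pentylbenzoic acid that carries the ring A acyl group on O4 and keeps its C1 carboxyl and C2 hydroxyl free. The sensitive points are the depside ester, an activated aryl ester that will not survive hydroxide or alkoxide, and the β-resorcylic acid of ring B, which loses its carboxyl group on heating or in strong acid, so the last operations have to be neutral and run at room temperature. The difficulty is one of differentiation, not of size: on ring A the two oxygen atoms must end up different (OH at C2, OMe at C4) beside a carboxyl that is flanked on both sides, and on ring B only the O4 hydroxyl may be acylated. The strategy rests on ring A being a salicylate whose C1 with its carboxyl carbon, C2 (OH) and C3 correspond to the ester-bearing carbon, the ketone carbon and the methyl carbon of an acetoacetate. Its C4 (OMe), C5 and C6 (propyl) form a three-carbon unit that stands at the carboxylic acid oxidation level at C4 and at the ketone level at C6. A ring assembled from these two pieces is formed with its two oxygens already distinct.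

## Retrosynthetic reasoning

**15 to 14.** The free carboxyl of ring B is masked to the end as the benzyl ester 14. Only the benzyl C–O bond is cut in the last step, by hydrogenolysis, so the depside ester and the decarboxylation-prone acid never meet base, acid or heat.

**14 to 10 and 13.** The C(=O)–O bond between the ring A carbonyl and O4 of ring B is the only bond joining the two halves. Cutting it gives the ring A acid 10 and benzyl olivetolate 13, and makes the route convergent. The forward step is a carbodiimide esterification that must acylate O4 of 13 only. It can do so because the 2-hydroxyls of both 10 and 13 are hydrogen-bonded to an ortho carbonyl and flanked, while the 4-hydroxyl of 13 is free and more acidic.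

**10 to 9.** The ring A acid is carried as its benzyl ester 9. A benzoate with two ortho substituents resists saponification, whereas the benzyl ester is cleaved by hydrogenolysis under neutral conditions.

**9 to 6 and 3.** Ring A is opened at C3–C4 and at C1–C6. This splits the ring into a C1–C2–C3 piece that already carries the ester, the bis(silyloxy)diene 6, and a C4–C5–C6 piece that carries the methoxy group and the propyl chain, the β,β-dimethoxy enone 3. The pieces are matched in polarity: 6 is nucleophilic at its terminal and central carbons, 3 is electrophilic at its acetal carbon and its ketone carbon. One step gains the ring, the ester and both differentiated oxygens. The forward reaction has to join the diene terminus to the acetal carbon and the ester-bearing carbon to the ketone, then lose one methoxy group and the ketone oxygen to aromatise.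

**6 to 5 to 4, and 3 to 1 and 2.** The diene 6 comes from benzyl acetoacetate 4 by two successive enol silylations through the silyl enol ether 5, so no skeletal bond is made. The enone 3 is cut at its C2–C3 bond into the ketene acetal 1 and butyryl chloride 2. The forward step is a C-acylation of the electron-rich alkene.

**13 to 12 to 11.** The benzyl ester 13 is cut at the O–benzyl bond to olivetolic acid 12. The C1–carboxyl bond of 12 is then cut back to commercial olivetol 11, which already holds the pentyl chain and both hydroxyls. The forward carboxylation must enter next to the pentyl group.

## Alternatives that were turned down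

Alternative 1: aryne route to ring A.
- Disconnection: the C6–propyl and C1–carboxyl bonds of ring A, which sit on neighbouring carbons, are cut back to an aryne.
- Forward key step: 1-fluoro-3,5-dimethoxybenzene A2 is lithiated next to fluorine by n-propyllithium A4 and loses fluoride to give 3,5-dimethoxybenzyne A3. A second equivalent of A4 adds to the aryne carbon remote from the methoxy group, and carboxylation of the aryl anion so formed gives 2,4-dimethoxy-6-propylbenzoic acid A1.
- For it: one flask sets both ortho substituents, and the inductive effect of the flanking methoxy group guides the regiochemistry of the addition to A3.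
- Against it: A1 has both oxygens methylated, so a chelation-directed demethylation at C2 is still needed on an acid that decarboxylates easily. Deprotonation of A2 between its two methoxy groups competes and produces no aryne. The aryl anion can add to A3 to give biaryls. A4 usually has to be prepared.
- Comparison: on step count this alternative is stronger, since A1 leads to 10 in two or three steps against five. The chosen route offers in its place a ring formed with OH and OMe already distinct, no cascade of three competing organolithium pathways, and an ester that is removed by hydrogenolysis.

Alternative 2: benzannulation from a diazo ketone.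
- Disconnection: ring A is cut into a four-carbon vinylketene unit (C2, C5, C6 and C1) and a two-carbon alkyne (C3 and C4).
- Forward key step: irradiation of ethyl (2E)-5-diazo-4-oxo-3-propylpent-2-enoate A6 triggers a Wolff rearrangement in which the alkenyl group migrates and a vinylketene results. This adds methoxyacetylene A7 to a cyclobutenone (C2–C3 and C4–C5 bonds). The cyclobutenone opens and recloses by a 6π electrocyclisation (C1–C2 bond) to ethyl 2-hydroxy-4-methoxy-6-propylbenzoate A5.
- For it: the polarisation of A7 fixes the regiochemistry, and OH and OMe arrive differentiated in A5, exactly as in the chosen route.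
- Against it: A7 is volatile, hazardous and not an article of commerce. A6 has to be built over several steps that end in a diazo transfer, and a diazo ketone conjugated to an electron-poor alkene is liable to dipolar cycloaddition between molecules. The step is photochemical. The ethyl ester of A5 is a benzoate with two ortho substituents, so it would need forcing hydrolysis that the benzyl ester 9 avoids.
- Comparison: the step count to A5 is about the same as that to 9, and the regiocontrol is as good. The chosen route uses bulk reagents, needs no photochemistry, and delivers the ester in the form required.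

Alternative 3: Diels–Alder construction of ring B.
- Disconnection: the C1–C2 and C5–C6 bonds of ring B are cut.
- Forward key step: (1Z)-1-methoxy-1,3-bis(trimethylsilyloxy)buta-1,3-diene A9 adds across benzyl oct-2-ynoate A10, with its terminal carbon bonding to the pentyl-bearing carbon. Loss of the methoxy group and desilylation give benzyl 2,4-dihydroxy-6-pentylbenzoate A8. A8 is the same compound as 13.
- For it: A8 is obtained in one ring-forming step with the benzyl ester in place, and the position of the carboxyl group is fixed by the polarity match. On this point the alternative is stronger than the chosen carboxylation of 11, which carries a regiochemical risk.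
- Against it: an ynoate such as A10, with a β-alkyl group and a single acceptor, is a weak dienophile, and A9 decomposes by silyl migration on heating. A10 has to be made. Above all, ring B is the easy ring: a route to A8 leaves the differentiated oxygens of ring A unsolved and needs a second ring synthesis beside it.
- Comparison: the chosen route puts its one demanding step on the ring that needs it and reaches 13, the counterpart of A8, from commercial 11 in two steps.

Key step: step 4

Assumption: 5 and 6 are drawn as the usually favoured geometric isomers; their double-bond geometry is lost in the arene and does not affect the route. The aldol intermediate 8 forms as a mixture of diastereomers whose two stereocentres vanish on dehydration, so its SMILES carries no configuration.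

## Route

Step 1
Reactants: 1 1,1-dimethoxyethene (ketene dimethyl acetal); 2 butyryl chloride
Product: 3 1,1-dimethoxyhex-1-en-3-one
Conditions: Et3N (1.2 equiv.), Et2O, 0 °C to rt; 2 added slowly to 1 and Et3N
Reagents that add atoms: none
Why: C-acylation of a ketene acetal: the electron-rich CH2 carbon of 1 attacks the acid chloride and Et3N removes the proton from the dialkoxycarbenium ion before chloride can demethylate it. If part of 2 is first converted into ethylketene, addition of 1 to the ketene followed by proton transfer leads to the same push–pull enone.

Step 2
Reactants: 4 benzyl acetoacetate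
Product: 5 benzyl (E)-3-(trimethylsilyloxy)but-2-enoate
Conditions: TMSCl (1.5 equiv.), Et3N (1.5 equiv.), toluene, rt
Reagents that add atoms: chlorotrimethylsilane, C[Si](C)(C)Cl
Why: O-silylation of the enol of a β-keto ester with TMSCl and a tertiary amine, the standard silyl enol ether formation; the conjugated silyloxy enoate is the stable product.

Step 3
Reactants: 5 benzyl (E)-3-(trimethylsilyloxy)but-2-enoate
Product: 6 (1Z)-1-benzyloxy-1,3-bis(trimethylsilyloxy)buta-1,3-diene
Conditions: LiN(i-Pr)2 (1.5 equiv.), THF, −78 °C; then TMSCl, −78 °C to rt; used crude
Reagents that add atoms: chlorotrimethylsilane, C[Si](C)(C)Cl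
Why: The lithium amide removes a γ-proton of the silyloxy enoate and the extended ester enolate is trapped on oxygen by TMSCl, the second stage of the standard preparation of 1,3-bis(silyloxy)buta-1,3-dienes. The diene is moisture-sensitive and is taken on without purification.

Step 4
Reactants: 6 (1Z)-1-benzyloxy-1,3-bis(trimethylsilyloxy)buta-1,3-diene; 3 1,1-dimethoxyhex-1-en-3-one
Product: 9 benzyl 2-hydroxy-4-methoxy-6-propylbenzoate, via benzyl (5E)-5-methoxy-3,7-dioxodec-5-enoate 7 (not isolated), via benzyl 2-hydroxy-4-methoxy-6-oxo-2-propylcyclohex-3-ene-1-carboxylate 8 (not isolated)
Conditions: TiCl4 (1.1 equiv.), CH2Cl2, 4 Å MS, −78 °C to 20 °C; aq. HCl work-up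
Reagents that add atoms: none
Why: TiCl4 binds the ketone oxygen of 3, and the unsubstituted terminal carbon of 6, its most nucleophilic position, adds in a Mukaiyama–Michael sense to the dimethoxy-bearing carbon to form the C3–C4 bond. The resulting titanium enolate expels one methoxy group, which gives the vinylogous ester 7 (held in the flask as the silyl enol ether of its β-keto ester) with the second methoxy group retained. The carbon between the two carbonyls of the β-keto ester then adds to the Lewis-acid-activated propyl ketone; this aldol step forms the C1–C6 bond and closes ring A in a 6-(enolendo)-exo-trig mode to give 8, and it needs the E geometry of the push–pull double bond of 7, which equilibrates readily under the Lewis acid. Dehydration of 8 and enolisation of the cyclohexadienone deliver the arene, so the two transient stereocentres of 8 disappear and no stereocentre has to be controlled. The closest known reaction type is the TiCl4-mediated formal [3+3] cyclocondensation of 1,3-bis(silyloxy)buta-1,3-dienes with β-keto acetals, 3-alkoxy enones and 3-silyloxy enones to salicylates. The step needs regioselectivity: the diene terminus must meet the acetal carbon and the ester-bearing carbon the ketone. This is secured by the push–pull polarisation of 3, whose acetal carbon is the conjugate position of the titanium-bound enone, and by the terminal carbon of 6 reacting faster than the internal one. Because the two electrophilic carbons differ in oxidation level, C4 emerges as OMe and C2 as OH without any later differentiation.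

Step 5
Reactants: 9 benzyl 2-hydroxy-4-methoxy-6-propylbenzoate
Product: 10 2-hydroxy-4-methoxy-6-propylbenzoic acid
Conditions: H2 (1 atm), Pd/C (10% Pd), EtOAc, rt
Reagents that add atoms: none
Why: Hydrogenolysis of the benzyl ester over palladium on carbon frees the hindered acid, which would resist saponification, under neutral conditions. The aryl methyl ether and the phenol are inert.

Step 6
Reactants: 11 olivetol (5-pentylbenzene-1,3-diol)
Product: 12 olivetolic acid (2,4-dihydroxy-6-pentylbenzoic acid)
Conditions: MeOMgOCO2Me (2 M in DMF, excess), 120 °C; then cold aq. HCl
Reagents that add atoms: methoxymagnesium methyl carbonate, COC(=O)O[Mg]OC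
Why: Kolbe–Schmitt-type ortho-carboxylation of a resorcinol with a magnesium methyl carbonate; the magnesium chelate between phenoxide and new carboxylate drives the otherwise reversible carboxylation. Entry at the carbon ortho to one hydroxyl and para to the other gives the 2,4-dihydroxy-6-pentyl pattern.

Step 7
Reactants: 12 olivetolic acid
Product: 13 benzyl olivetolate (benzyl 2,4-dihydroxy-6-pentylbenzoate)
Conditions: BnBr (1.05 equiv.), KHCO3 (1.1 equiv.), DMF, rt
Reagents that add atoms: benzyl bromide, BrCc1ccccc1
Why: SN2 alkylation of the carboxylate by benzyl bromide; KHCO3 deprotonates only the carboxylic acid, so the phenols stay protonated and are not benzylated.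

Step 8
Reactants: 10 2-hydroxy-4-methoxy-6-propylbenzoic acid; 13 benzyl olivetolate
Product: 14 benzyl 2-hydroxy-4-[(2-hydroxy-4-methoxy-6-propylbenzoyl)oxy]-6-pentylbenzoate
Conditions: DCC (1.1 equiv.), toluene–Et2O, 0 °C to rt
Reagents that add atoms: none
Why: Carbodiimide esterification through the O-acylisourea of 10. The 4-hydroxyl of 13 is the only phenol not held in a hydrogen bond to an ortho carbonyl and not flanked, so the depside ester should form at O4 of ring B.

Step 9
Reactants: 14 benzyl 2-hydroxy-4-[(2-hydroxy-4-methoxy-6-propylbenzoyl)oxy]-6-pentylbenzoate
Product: 15 stenosporic acid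
Conditions: H2 (1 atm), Pd/C (10% Pd), EtOAc, rt
Reagents that add atoms: none
Why: Hydrogenolysis of the benzyl ester; the depside aryl ester, the phenols and the methyl ether are inert to H2 over Pd/C at room temperature. No base, acid or heat reaches the decarboxylation-prone product.

## Compound list

1 | 1,1-dimethoxyethene (ketene dimethyl acetal) | C=C(OC)OC | starting material
2 | butyryl chloride | CCCC(Cl)=O | starting material
3 | 1,1-dimethoxyhex-1-en-3-one | CCCC(=O)C=C(OC)OC | intermediate
4 | benzyl acetoacetate | CC(=O)CC(=O)OCc1ccccc1 | starting material
5 | benzyl (E)-3-(trimethylsilyloxy)but-2-enoate | C/C(O[Si](C)(C)C)=C\C(=O)OCc1ccccc1 | intermediate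
6 | (1Z)-1-benzyloxy-1,3-bis(trimethylsilyloxy)buta-1,3-diene | C=C(O[Si](C)(C)C)/C=C(/OCc1ccccc1)O[Si](C)(C)C | intermediate
7 | benzyl (5E)-5-methoxy-3,7-dioxodec-5-enoate (open-chain adduct, present in the flask as its silyl enol ether or titanium chelate; not isolated) | CCCC(=O)/C=C(/OC)CC(=O)CC(=O)OCc1ccccc1 | intermediate
8 | benzyl 2-hydroxy-4-methoxy-6-oxo-2-propylcyclohex-3-ene-1-carboxylate (aldol intermediate, mixture of diastereomers; not isolated) | CCCC1(O)C=C(OC)CC(=O)C1C(=O)OCc1ccccc1 | intermediate
9 | benzyl 2-hydroxy-4-methoxy-6-propylbenzoate | CCCc1cc(OC)cc(O)c1C(=O)OCc1ccccc1 | intermediate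
10 | 2-hydroxy-4-methoxy-6-propylbenzoic acid | CCCc1cc(OC)cc(O)c1C(=O)O | intermediate
11 | olivetol (5-pentylbenzene-1,3-diol) | CCCCCc1cc(O)cc(O)c1 | starting material
12 | olivetolic acid (2,4-dihydroxy-6-pentylbenzoic acid) | CCCCCc1cc(O)cc(O)c1C(=O)O | intermediate
13 | benzyl olivetolate (benzyl 2,4-dihydroxy-6-pentylbenzoate) | CCCCCc1cc(O)cc(O)c1C(=O)OCc1ccccc1 | intermediate
14 | benzyl 2-hydroxy-4-[(2-hydroxy-4-methoxy-6-propylbenzoyl)oxy]-6-pentylbenzoate | CCCCCc1cc(OC(=O)c2c(O)cc(OC)cc2CCC)cc(O)c1C(=O)OCc1ccccc1 | intermediate
15 | stenosporic acid | CCCCCc1cc(OC(=O)c2c(O)cc(OC)cc2CCC)cc(O)c1C(=O)O | target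

## Step count and risk

Total step count: 9. Longest linear sequence: 6 steps (4 to 5 to 6 to 9 to 10 to 14 to 15; steps 2, 3, 4, 5, 8 and 9).

**Step 4 (key step).**
- What may go wrong: the regiochemistry may reverse through initial 1,2-addition of the diene terminus to the ketone, because both the ketone carbon and the acetal carbon of 3 are electrophilic under TiCl4. Chloride may demethylate the activated ketene acetal to a β-keto ester. The sequence may stop at the open-chain stage, or close through oxygen to a pyranone instead of through carbon.
- Fallback, from 4 back to 9: benzyl acetoacetate 4 and methyl (E)-hex-2-enoate undergo Michael addition and Claisen ring closure under sodium benzyloxide in benzyl alcohol–toluene at reflux, giving benzyl 2,4-dioxo-6-propylcyclohexane-1-carboxylate F1. Bromination and dehydrobromination (Br2, 1 equiv., DMF, 0 °C, then warming) aromatise it to benzyl 2,4-dihydroxy-6-propylbenzoate F2. MeI and K2CO3 in acetone then methylate only the 4-hydroxyl, since the 2-hydroxyl is hydrogen-bonded to the ester, and this gives 9.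

**Step 1.**
- What may go wrong: Et3N may dehydrochlorinate 2 to ethylketene, which can dimerise or close with 1 to a cyclobutanone. The acid-sensitive push–pull enone may be hydrolysed or demethylated during work-up and purification. The ketene acetal may polymerise.
- Fallback, from 2 back to 3: butyryl chloride 2 acylates 1,1-dichloroethene under AlCl3 in CH2Cl2 (Friedel–Crafts-type alkene acylation) to give 1,1,1-trichlorohexan-3-one F3. This loses HCl on distillation or with a mild base to give 1,1-dichlorohex-1-en-3-one F4. Two successive addition–eliminations with NaOMe (2 equiv.) in MeOH at 0 °C replace both vinylic chlorides and give 3.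

**Step 6.**
- What may go wrong: carboxylation may enter between the two hydroxyls instead of next to the pentyl group, since both positions are ortho to a phenoxide. The reversible reaction may stop short of full conversion, and the product may decarboxylate during acidic work-up.
- Fallback, from 11 back to 12: Vilsmeier–Haack formylation of olivetol 11 (POCl3, DMF) places the electrophile para to one hydroxyl and next to the pentyl chain, giving 2,4-dihydroxy-6-pentylbenzaldehyde F5. Lindgren–Pinnick oxidation (NaClO2, NaH2PO4, sulfamic acid as chlorine scavenger, aqueous dioxane) converts the aldehyde into 12.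

**Step 8.**
- What may go wrong: the O-acylisourea of the hindered acid may rearrange to the N-acylurea faster than it is intercepted. Acylation may occur at a 2-hydroxyl. Acid 10 may self-esterify through its own phenol.
- Fallback, from 9 to 15: the phenol of 9 is benzylated (BnBr, K2CO3, DMF, 60 °C) to benzyl 2-(benzyloxy)-4-methoxy-6-propylbenzoate F6. Its ester is cleaved under forcing conditions that are harmless at this stage, where neither the depside nor the β-resorcylic acid is present (KOH, DMSO–H2O, 80 °C), to give 2-(benzyloxy)-4-methoxy-6-propylbenzoic acid F7. Oxalyl chloride with catalytic DMF gives 2-(benzyloxy)-4-methoxy-6-propylbenzoyl chloride F8. F8 acylates the 4-hydroxyl of 13 in pyridine–CH2Cl2 to give benzyl 4-{[2-(benzyloxy)-4-methoxy-6-propylbenzoyl]oxy}-2-hydroxy-6-pentylbenzoate F9. Hydrogenolysis of both benzyl groups (H2, Pd/C, EtOAc, rt) then gives 15 directly.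

## Further compounds

F1 | step 4 | benzyl 2,4-dioxo-6-propylcyclohexane-1-carboxylate (racemic, mixture of diastereomers and enol forms) | CCCC1CC(=O)CC(=O)C1C(=O)OCc1ccccc1
F2 | step 4 | benzyl 2,4-dihydroxy-6-propylbenzoate | CCCc1cc(O)cc(O)c1C(=O)OCc1ccccc1
F3 | step 1 | 1,1,1-trichlorohexan-3-one | CCCC(=O)CC(Cl)(Cl)Cl
F4 | step 1 | 1,1-dichlorohex-1-en-3-one | CCCC(=O)C=C(Cl)Cl
F5 | step 6 | 2,4-dihydroxy-6-pentylbenzaldehyde | CCCCCc1cc(O)cc(O)c1C=O
F6 | step 8 | benzyl 2-(benzyloxy)-4-methoxy-6-propylbenzoate | CCCc1cc(OC)cc(OCc2ccccc2)c1C(=O)OCc1ccccc1
F7 | step 8 | 2-(benzyloxy)-4-methoxy-6-propylbenzoic acid | CCCc1cc(OC)cc(OCc2ccccc2)c1C(=O)O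
F8 | step 8 | 2-(benzyloxy)-4-methoxy-6-propylbenzoyl chloride | CCCc1cc(OC)cc(OCc2ccccc2)c1C(=O)Cl
F9 | step 8 | benzyl 4-{[2-(benzyloxy)-4-methoxy-6-propylbenzoyl]oxy}-2-hydroxy-6-pentylbenzoate | CCCCCc1cc(OC(=O)c2c(OCc3ccccc3)cc(OC)cc2CCC)cc(O)c1C(=O)OCc1ccccc1
A1 | alternative 1 | 2,4-dimethoxy-6-propylbenzoic acid | CCCc1cc(OC)cc(OC)c1C(=O)O
A2 | alternative 1 | 1-fluoro-3,5-dimethoxybenzene | COc1cc(F)cc(OC)c1
A3 | alternative 1 | 3,5-dimethoxybenzyne | COC1=CC(OC)=CC#C1
A4 | alternative 1 | n-propyllithium | [Li]CCC
A5 | alternative 2 | ethyl 2-hydroxy-4-methoxy-6-propylbenzoate | CCCc1cc(OC)cc(O)c1C(=O)OCC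
A6 | alternative 2 | ethyl (2E)-5-diazo-4-oxo-3-propylpent-2-enoate | CCC/C(=C\C(=O)OCC)C(=O)C=[N+]=[N-]
A7 | alternative 2 | methoxyacetylene | COC#C
A8 | alternative 3 | benzyl 2,4-dihydroxy-6-pentylbenzoate | CCCCCc1cc(O)cc(O)c1C(=O)OCc1ccccc1
A9 | alternative 3 | (1Z)-1-methoxy-1,3-bis(trimethylsilyloxy)buta-1,3-diene | C=C(O[Si](C)(C)C)/C=C(/OC)O[Si](C)(C)C
A10 | alternative 3 | benzyl oct-2-ynoate | CCCCCC#CC(=O)OCc1ccccc1
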